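## Retrosynthetic overview

1. Ring atoms are numbered C1 (stereocentre bearing the side chain), C2 (C–CH3, sp2), C3 (=CH), C4 and C5 (CH2), C6 (C(CH3)2). The oleate ester and a silyl ether are disconnected last; the C2=C3 alkene is traced back to the C3 ketone 15 through its more substituted enol triflate.
2. Ketone 15 is opened at C5–C6: the only ring is formed by a hydrogen-atom-transfer-initiated 6-endo radical cyclisation of the acyclic vinyl ketone 14, in which C6 is still the inner carbon of an isopropenyl group.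
3. Enabling feature: C6 is a quaternary ring carbon with two methyl groups, bonded directly to the ring CH2 C5. One methyl can therefore be carried as the =CH2 of an isopropenyl group (a latent tertiary radical at C6), and the C2=C3 ring alkene allows a carbonyl at C3 that makes C4=C5 a radical acceptor.
4. 14 is traced to (2E,6E)-farnesol: oxidation at C12, propanoate formation, and an enantioselective Ireland–Claisen rearrangement that joins C2 to farnesol C10 (= C1, the only stereocentre) and leaves farnesol C11/C12 as the isopropenyl group (= C6 and one of its methyls). CH2=CHMgBr supplies C4 and C5.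
5. Farnesol C1–C9 is carried through unchanged as the (2E,6E) side chain; one ring, formed in step 7.

Key step: step 7

Assumption: the (4R,5R) boron controller 6 is taken to be the enantiomer that gives (3R)-9 (the later (S) ring centre). The sense of induction must be confirmed on the first run; if it is the reverse, the (4S,5S) enantiomer is used and nothing else changes.

Remark: the methyl-bearing centre next to it (later C2) is erased in step 8, so its configuration is of no consequence. The isomer expected from a Z(O) ketene acetal is drawn.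

## Route

Step 1
Reactants: 1 (2E,6E)-farnesol
Product: 2 tert-butyldiphenyl{[(2E,6E)-3,7,11-trimethyldodeca-2,6,10-trien-1-yl]oxy}silane
Conditions: t-BuPh2SiCl, imidazole, DMF, 0 °C to rt
Reagents that add atoms: tert-butyl(chloro)diphenylsilane, CC(C)(C)[Si](Cl)(c1ccccc1)c1ccccc1
Why: Standard silylation of a primary allylic alcohol; the bulky silyl ether should survive the basic, Lewis acidic, radical and palladium conditions of steps 2 to 9.

Step 2
Reactants: 2 farnesyl tert-butyldiphenylsilyl ether
Product: 3 (2E,6E,10E)-12-[(tert-butyldiphenylsilyl)oxy]-2,6,10-trimethyldodeca-2,6,10-trien-1-ol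
Conditions: SeO2 (0.1 equiv), t-BuOOH (3 equiv), salicylic acid (0.1 equiv), CH2Cl2, 0 °C to rt
Reagents that add atoms: tert-butyl hydroperoxide, CC(C)(C)OO (terminal oxygen source; the oxygen is relayed through selenium dioxide, O=[Se]=O)
Why: Riley-type allylic oxidation (ene reaction, then [2,3]-sigmatropic shift) is known to pick the (E)-methyl group of the terminal trisubstituted alkene of farnesyl derivatives and should give the (E)-allylic alcohol without touching the alkene geometries.

Step 3
Reactants: 3 the C12 allylic alcohol, 4 propanoic anhydride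
Product: 5 (2E,6E,10E)-12-[(tert-butyldiphenylsilyl)oxy]-2,6,10-trimethyldodeca-2,6,10-trien-1-yl propanoate
Conditions: Et3N, DMAP (cat.), CH2Cl2, 0 °C to rt
Reagents that add atoms: none
Why: DMAP-catalysed acylation of an unhindered primary allylic alcohol; no stereocentre is formed.

Step 4
Reactants: 5 the allylic propanoate, 6 (4R,5R)-2-bromo-1,3-bis{[3,5-bis(trifluoromethyl)phenyl]sulfonyl}-4,5-diphenyl-1,3,2-diazaborolidine
Product: 9 (2R,3R,6E,10E)-12-[(tert-butyldiphenylsilyl)oxy]-2,6,10-trimethyl-3-(prop-1-en-2-yl)dodeca-6,10-dienoic acid, via boron ketene acetal 7 (not isolated), via boryl carboxylate 8 (not isolated)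
Conditions: 6 (1.2 equiv), i-Pr2NEt (1.5 equiv), CH2Cl2, −78 °C, then −20 °C to rt (prolonged); aqueous work-up with recovery of the bis-sulfonamide
Reagents that add atoms: none
Why: Enantioselective Ireland–Claisen rearrangement: soft enolisation with the chiral bromoborane gives the Z(O) boron ketene acetal, whose [3,3] shift through a chair transition state on the (E)-alkene forms the C2–C1 bond (ring numbering) with syn relative configuration, while the C2-symmetric sulfonamide ligand on boron selects the enolate face and so sets the (3R) centre that becomes C1 of the ring.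

Step 5
Reactants: 9 the (2R,3R)-acid
Product: 11 (2R,3R,6E,10E)-12-[(tert-butyldiphenylsilyl)oxy]-N-methoxy-N,2,6,10-tetramethyl-3-(prop-1-en-2-yl)dodeca-6,10-dienamide, via acyl imidazolide 10 (not isolated)
Conditions: 1,1'-carbonyldiimidazole, CH2Cl2, rt; then MeNHOMe·HCl, rt
Reagents that add atoms: N,O-dimethylhydroxylamine hydrochloride, CNOC.Cl; 1,1'-carbonyldiimidazole, O=C(n1ccnc1)n1ccnc1 (its atoms are kept only in 10)
Why: Acyl imidazolide activation followed by aminolysis is a mild amide formation that tolerates the α-branched acid and the alkenes; the stereocentres are untouched.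

Step 6
Reactants: 11 the N-methoxy-N-methyl amide, 12 vinylmagnesium bromide
Product: 14 (4R,5R,8E,12E)-14-[(tert-butyldiphenylsilyl)oxy]-4,8,12-trimethyl-5-(prop-1-en-2-yl)tetradeca-1,8,12-trien-3-one, via magnesium hemiaminal chelate 13 (not isolated)
Conditions: CH2=CHMgBr (3 equiv), THF, −78 to 0 °C; inverse quench into cold 1 M HCl
Reagents that add atoms: none
Why: Weinreb ketone synthesis: the stable five-membered magnesium chelate prevents over-addition, and the cold acidic inverse quench keeps the liberated hydroxylamine from adding to the new vinyl ketone.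

Step 7
Reactants: 14 the acyclic vinyl ketone
Product: 15 (2R,3R)-3-[(3E,7E)-9-[(tert-butyldiphenylsilyl)oxy]-3,7-dimethylnona-3,7-dien-1-yl]-2,4,4-trimethylcyclohexan-1-one
Conditions: Fe(acac)3 (30 mol %), PhSiH3 (2.5 equiv), EtOH/ethylene glycol 5:1, 0.01 M, 60 °C
Reagents that add atoms: none
Why: Fe(acac)3 and PhSiH3 in ethanol form an iron hydride that transfers a hydrogen atom to the CH2 terminus of the isopropenyl group of 14, which turns that carbon into the second methyl group and leaves a nucleophilic tertiary radical at C6; this radical adds to the unsubstituted terminus C5 of the vinyl ketone, and the α-keto radical at C4 is reduced by divalent iron to the enolate and protonated by ethanol. The closest known reaction type is the iron-catalysed reductive olefin–enone coupling (hydrogen-atom-transfer Giese reaction), which builds quaternary carbons and has been run intramolecularly, combined with the ring-closure mode known from tin hydride cyclisations of radicals onto vinyl ketones whose carbonyl lies inside the new ring. The ring closes 6-endo-trig, because 5-exo attack at C4 would place the nucleophilic radical on the α-carbon of the enone and give a primary radical. No stereocentre arises at C6 (two identical methyl groups); C1 is neither radical nor acceptor carbon and keeps the configuration set in step 4, and C2 is expected to stay trans to the side chain, its epimer being equally usable since the centre is erased in step 8. The selectivity needed is chemoselectivity among four alkenes: the isopropenyl group is the least hindered electron-rich alkene and the fastest unactivated hydrogen-atom acceptor compared with the two trisubstituted side-chain alkenes, and the polarity-matched, unhindered vinyl ketone should capture the C6 radical much faster than the electron-rich C3'=C4' alkene of the side chain; high dilution suppresses intermolecular addition.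

Step 8
Reactants: 15 the cyclohexanone
Product: 16 (3S)-3-[(3E,7E)-9-[(tert-butyldiphenylsilyl)oxy]-3,7-dimethylnona-3,7-dien-1-yl]-2,4,4-trimethylcyclohex-1-en-1-yl trifluoromethanesulfonate
Conditions: Tf2O (1.3 equiv), 2,6-di-tert-butyl-4-methylpyridine (1.5 equiv), CH2Cl2, 0 °C to rt
Reagents that add atoms: trifluoromethanesulfonic anhydride, O=S(=O)(OS(=O)(=O)C(F)(F)F)C(F)(F)F
Why: O-triflation with the anhydride and a hindered pyridine runs under equilibrating enolisation and should favour the more substituted enol triflate, which fixes the double bond between C2 and C3 and erases the C2 centre, while C1 is not enolisable and is untouched.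

Step 9
Reactants: 16 the enol triflate
Product: 17 tert-butyldiphenyl{[(2E,6E)-3,7-dimethyl-9-[(1S)-2,6,6-trimethylcyclohex-2-en-1-yl]nona-2,6-dien-1-yl]oxy}silane
Conditions: Pd(OAc)2 (5 mol %), PPh3 (10 mol %), HCO2H (3 equiv), n-Bu3N (4 equiv), DMF, 60 °C
Reagents that add atoms: none
Why: Palladium-catalysed formate reduction of an enol triflate (oxidative addition to zerovalent palladium, formate exchange, loss of CO2, reductive elimination) replaces the triflate by hydrogen without moving the alkene or touching the allylic C1–H.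

Step 10
Reactants: 17 the silyl ether
Product: 18 (2E,6E)-3,7-dimethyl-9-[(1S)-2,6,6-trimethylcyclohex-2-en-1-yl]nona-2,6-dien-1-ol
Conditions: Bu4NF (1.5 equiv), THF, 0 °C to rt
Reagents that add atoms: none
Why: Fluoride-induced cleavage of the Si–O bond is neutral enough to leave the three alkenes and the allylic stereocentre unchanged.

Step 11
Reactants: 18 the diterpene alcohol, 19 oleic acid
Product: 21 (2E,6E)-3,7-dimethyl-9-[(1S)-2,6,6-trimethylcyclohex-2-en-1-yl]nona-2,6-dien-1-yl (9Z)-octadec-9-enoate, via O-acylisourea 20 (not isolated)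
Conditions: N,N'-dicyclohexylcarbodiimide (1.3 equiv), DMAP (0.1 equiv), CH2Cl2, 0 °C to rt
Reagents that add atoms: N,N'-dicyclohexylcarbodiimide, C(=NC1CCCCC1)=NC1CCCCC1 (its atoms are kept only in 20)
Why: Steglich esterification through the O-acylisourea and the acylpyridinium ion acylates the primary allylic alcohol under neutral conditions, so neither the (Z)-alkene of the acid nor the allylic ester should isomerise.

## Compound list

1 | (2E,6E)-farnesol, (2E,6E)-3,7,11-trimethyldodeca-2,6,10-trien-1-ol | OC/C=C(\C)CC/C=C(\C)CCC=C(C)C | starting material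
2 | tert-butyldiphenyl{[(2E,6E)-3,7,11-trimethyldodeca-2,6,10-trien-1-yl]oxy}silane | CC(C)(C)[Si](c1ccccc1)(c1ccccc1)OC/C=C(\C)CC/C=C(\C)CCC=C(C)C | intermediate
3 | (2E,6E,10E)-12-[(tert-butyldiphenylsilyl)oxy]-2,6,10-trimethyldodeca-2,6,10-trien-1-ol | CC(C)(C)[Si](c1ccccc1)(c1ccccc1)OC/C=C(\C)CC/C=C(\C)CC/C=C(\C)CO | intermediate
4 | propanoic anhydride | CCC(=O)OC(=O)CC | starting material
5 | (2E,6E,10E)-12-[(tert-butyldiphenylsilyl)oxy]-2,6,10-trimethyldodeca-2,6,10-trien-1-yl propanoate | CC(C)(C)[Si](c1ccccc1)(c1ccccc1)OC/C=C(\C)CC/C=C(\C)CC/C=C(\C)COC(=O)CC | intermediate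
6 | (4R,5R)-2-bromo-1,3-bis{[3,5-bis(trifluoromethyl)phenyl]sulfonyl}-4,5-diphenyl-1,3,2-diazaborolidine (stoichiometric chiral controller, made beforehand from the bis-sulfonamide and BBr3) | BrB1N(S(=O)(=O)c2cc(C(F)(F)F)cc(C(F)(F)F)c2)[C@H](c2ccccc2)[C@@H](c2ccccc2)N1S(=O)(=O)c1cc(C(F)(F)F)cc(C(F)(F)F)c1 | starting material
7 | boron ketene acetal of 5 (enol oxygen on the boron of 6 in place of bromine; methyl cis to O–B) | CC(C)(C)[Si](c1ccccc1)(c1ccccc1)OC/C=C(\C)CC/C=C(\C)CC/C=C(\C)CO/C(OB1N(S(=O)(=O)c2cc(C(F)(F)F)cc(C(F)(F)F)c2)[C@H](c2ccccc2)[C@@H](c2ccccc2)N1S(=O)(=O)c1cc(C(F)(F)F)cc(C(F)(F)F)c1)=C/C | intermediate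
8 | boryl carboxylate of 9 (carboxyl oxygen on the boron of the diazaborolidine) | CC(C)(C)[Si](c1ccccc1)(c1ccccc1)OC/C=C(\C)CC/C=C(\C)CC[C@@H](C(C)=C)[C@@H](C)C(=O)OB1N(S(=O)(=O)c2cc(C(F)(F)F)cc(C(F)(F)F)c2)[C@H](c2ccccc2)[C@@H](c2ccccc2)N1S(=O)(=O)c1cc(C(F)(F)F)cc(C(F)(F)F)c1 | intermediate
9 | (2R,3R,6E,10E)-12-[(tert-butyldiphenylsilyl)oxy]-2,6,10-trimethyl-3-(prop-1-en-2-yl)dodeca-6,10-dienoic acid | CC(C)(C)[Si](c1ccccc1)(c1ccccc1)OC/C=C(\C)CC/C=C(\C)CC[C@@H](C(C)=C)[C@@H](C)C(=O)O | intermediate
10 | acyl imidazolide of 9, 1-acyl-1H-imidazole | CC(C)(C)[Si](c1ccccc1)(c1ccccc1)OC/C=C(\C)CC/C=C(\C)CC[C@@H](C(C)=C)[C@@H](C)C(=O)n1ccnc1 | intermediate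
11 | (2R,3R,6E,10E)-12-[(tert-butyldiphenylsilyl)oxy]-N-methoxy-N,2,6,10-tetramethyl-3-(prop-1-en-2-yl)dodeca-6,10-dienamide | CC(C)(C)[Si](c1ccccc1)(c1ccccc1)OC/C=C(\C)CC/C=C(\C)CC[C@@H](C(C)=C)[C@@H](C)C(=O)N(C)OC | intermediate
12 | vinylmagnesium bromide | C=C[Mg]Br | starting material
13 | bromomagnesium salt of the tetrahedral adduct of 11 and 12 (N-methoxy-N-methyl hemiaminal, either configuration at the new carbon) | CC(C)(C)[Si](c1ccccc1)(c1ccccc1)OC/C=C(\C)CC/C=C(\C)CC[C@@H](C(C)=C)[C@@H](C)C(O[Mg]Br)(C=C)N(C)OC | intermediate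
14 | (4R,5R,8E,12E)-14-[(tert-butyldiphenylsilyl)oxy]-4,8,12-trimethyl-5-(prop-1-en-2-yl)tetradeca-1,8,12-trien-3-one | CC(C)(C)[Si](c1ccccc1)(c1ccccc1)OC/C=C(\C)CC/C=C(\C)CC[C@@H](C(C)=C)[C@@H](C)C(=O)C=C | intermediate
15 | (2R,3R)-3-[(3E,7E)-9-[(tert-butyldiphenylsilyl)oxy]-3,7-dimethylnona-3,7-dien-1-yl]-2,4,4-trimethylcyclohexan-1-one (methyl and side chain trans) | CC(C)(C)[Si](c1ccccc1)(c1ccccc1)OC/C=C(\C)CC/C=C(\C)CC[C@@H]1[C@@H](C)C(=O)CCC1(C)C | intermediate
16 | (3S)-3-[(3E,7E)-9-[(tert-butyldiphenylsilyl)oxy]-3,7-dimethylnona-3,7-dien-1-yl]-2,4,4-trimethylcyclohex-1-en-1-yl trifluoromethanesulfonate | CC(C)(C)[Si](c1ccccc1)(c1ccccc1)OC/C=C(\C)CC/C=C(\C)CC[C@@H]1C(C)=C(OS(=O)(=O)C(F)(F)F)CCC1(C)C | intermediate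
17 | tert-butyldiphenyl{[(2E,6E)-3,7-dimethyl-9-[(1S)-2,6,6-trimethylcyclohex-2-en-1-yl]nona-2,6-dien-1-yl]oxy}silane | CC(C)(C)[Si](c1ccccc1)(c1ccccc1)OC/C=C(\C)CC/C=C(\C)CC[C@@H]1C(C)=CCCC1(C)C | intermediate
18 | (2E,6E)-3,7-dimethyl-9-[(1S)-2,6,6-trimethylcyclohex-2-en-1-yl]nona-2,6-dien-1-ol | OC/C=C(\C)CC/C=C(\C)CC[C@@H]1C(C)=CCCC1(C)C | intermediate
19 | oleic acid, (9Z)-octadec-9-enoic acid | CCCCCCCC/C=C\CCCCCCCC(=O)O | starting material
20 | O-oleoyl-N,N'-dicyclohexylisourea | CCCCCCCC/C=C\CCCCCCCC(=O)OC(=NC1CCCCC1)NC1CCCCC1 | intermediate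
21 | (2E,6E)-3,7-dimethyl-9-[(1S)-2,6,6-trimethylcyclohex-2-en-1-yl]nona-2,6-dien-1-yl (9Z)-octadec-9-enoate | CCCCCCCC/C=C\CCCCCCCC(=O)OC/C=C(\C)CC/C=C(\C)CC[C@@H]1C(C)=CCCC1(C)C | target

## Step count and risks

Total step count: 11 (controller 6 is a separately prepared, recoverable reagent).
Longest linear sequence: 11 steps, from 1 to 21.

Steps most likely to fail:

**Step 7 (key step).** What may go wrong:
- hydrogen-atom transfer to the vinyl ketone instead of the isopropenyl group, which would reduce the acceptor or start a cyclisation from C4 onto the isopropenyl CH2;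
- capture of the C6 radical by the C3'=C4' side-chain alkene;
- reversible hydrogen-atom transfer at C1–H, which would erode the stereocentre.

Fallback, setting out from 11 and returning at 15: the radical precursor is installed before the enone exists. Markovnikov hydrochlorination of the isopropenyl group of 11 (Co(BF4)2·6H2O with a salicylaldimine ligand, t-BuOOH, PhSiH3, TsCl, EtOH) would give the tertiary chloride (2R,3R,6E,10E)-12-[(tert-butyldiphenylsilyl)oxy]-3-(2-chloropropan-2-yl)-N-methoxy-N,2,6,10-tetramethyldodeca-6,10-dienamide F1. This relies on the same preference for the 1,1-disubstituted alkene, but no acceptor competes. Addition of CH2=CHMgBr as in step 6 would pass through the magnesium hemiaminal chelate F2 (not isolated) to the chloro vinyl ketone (4R,5R,8E,12E)-14-[(tert-butyldiphenylsilyl)oxy]-5-(2-chloropropan-2-yl)-4,8,12-trimethyltetradeca-1,8,12-trien-3-one F3. Slow addition of Bu3SnH with AIBN in benzene at 80 °C would then generate the same C6 radical by chlorine abstraction and close the C5–C6 bond in the same 6-endo mode to give 15, with no metal hydride present.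

**Step 8.** What may go wrong: enolisation toward C4 instead of C2, so that the triflate is formed on the wrong side of the carbonyl, or acid-induced loss of the allylic silyl ether. Fallback, setting out from 15 and returning at 16: equilibrating silylation (Me3SiCl, NaI, Et3N, MeCN) would give the more substituted trimethylsilyl enol ether F4, which can be purified. MeLi in THF at 0 °C would release the regiodefined lithium enolate F5 (not isolated), and trapping with N-(5-chloropyridin-2-yl)-1,1,1-trifluoro-N-(trifluoromethylsulfonyl)methanesulfonamide would give 16.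

**Step 4.** What may go wrong: a slow sigmatropic shift of the hindered boron ketene acetal, with attrition of the silyl ether under prolonged Lewis acidic conditions, or insufficient facial selectivity. Fallback, setting out from 5 and returning at 9: Ireland–Claisen rearrangement with LiN(i-Pr)2 and Me3SiCl in THF–DMPU (−78 °C to rt) would pass through the trimethylsilyl ketene acetal F6 (not isolated, methyl cis to O–Si) and the racemic trimethylsilyl ester F7 (not isolated). Hydrolysis would give the racemic syn acid, that is 9 together with its (2S,3S) enantiomer F8. Preparative chromatography on a chiral stationary phase would remove F8 and return to 9.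

Further compounds
F1 | step 7 | (2R,3R,6E,10E)-12-[(tert-butyldiphenylsilyl)oxy]-3-(2-chloropropan-2-yl)-N-methoxy-N,2,6,10-tetramethyldodeca-6,10-dienamide | CC(C)(C)[Si](c1ccccc1)(c1ccccc1)OC/C=C(\C)CC/C=C(\C)CC[C@@H](C(C)(C)Cl)[C@@H](C)C(=O)N(C)OC
F2 | step 7 | bromomagnesium salt of the tetrahedral adduct of F1 and vinylmagnesium bromide | CC(C)(C)[Si](c1ccccc1)(c1ccccc1)OC/C=C(\C)CC/C=C(\C)CC[C@@H](C(C)(C)Cl)[C@@H](C)C(O[Mg]Br)(C=C)N(C)OC
F3 | step 7 | (4R,5R,8E,12E)-14-[(tert-butyldiphenylsilyl)oxy]-5-(2-chloropropan-2-yl)-4,8,12-trimethyltetradeca-1,8,12-trien-3-one | CC(C)(C)[Si](c1ccccc1)(c1ccccc1)OC/C=C(\C)CC/C=C(\C)CC[C@@H](C(C)(C)Cl)[C@@H](C)C(=O)C=C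
F4 | step 8 | {[(3S)-3-[(3E,7E)-9-[(tert-butyldiphenylsilyl)oxy]-3,7-dimethylnona-3,7-dien-1-yl]-2,4,4-trimethylcyclohex-1-en-1-yl]oxy}trimethylsilane | CC(C)(C)[Si](c1ccccc1)(c1ccccc1)OC/C=C(\C)CC/C=C(\C)CC[C@@H]1C(C)=C(O[Si](C)(C)C)CCC1(C)C
F5 | step 8 | lithium (3S)-3-[(3E,7E)-9-[(tert-butyldiphenylsilyl)oxy]-3,7-dimethylnona-3,7-dien-1-yl]-2,4,4-trimethylcyclohex-1-en-1-olate | CC(C)(C)[Si](c1ccccc1)(c1ccccc1)OC/C=C(\C)CC/C=C(\C)CC[C@@H]1C(C)=C(O[Li])CCC1(C)C
F6 | step 4 | trimethylsilyl ketene acetal of 5 (methyl cis to O–Si) | CC(C)(C)[Si](c1ccccc1)(c1ccccc1)OC/C=C(\C)CC/C=C(\C)CC/C=C(\C)CO/C(O[Si](C)(C)C)=C/C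
F7 | step 4 | trimethylsilyl ester of the syn acid, formed as the racemate ((2R,3R) enantiomer drawn) | CC(C)(C)[Si](c1ccccc1)(c1ccccc1)OC/C=C(\C)CC/C=C(\C)CC[C@@H](C(C)=C)[C@@H](C)C(=O)O[Si](C)(C)C
F8 | step 4 | (2S,3S,6E,10E)-12-[(tert-butyldiphenylsilyl)oxy]-2,6,10-trimethyl-3-(prop-1-en-2-yl)dodeca-6,10-dienoic acid, the enantiomer of 9 | CC(C)(C)[Si](c1ccccc1)(c1ccccc1)OC/C=C(\C)CC/C=C(\C)CC[C@H](C(C)=C)[C@H](C)C(=O)O
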